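**Remark.** The SMILES is read as the trans-(2R,3R)-dihydroflavonol 3,5,7-trihydroxy-8-methoxy-6-prenylflavanone. Flavonoid numbering (O1, C2–C8a) is used for the target. In open-chain precursors the aryl carbons are primed, C1' carrying the carbonyl, so that O–C2' becomes O1, C3' becomes C8 and C5' becomes C6.

## The problem

The target 15 is a chroman-4-one (ring C fused to ring A through C4a–C8a) with a phenyl group on C2 and a free carbinol on C3. Ring A is hexasubstituted and carries four oxygens in four different states (O1 in ring C, the chelated 5-OH, the 7-OH, the 8-OMe) plus one C-prenyl group on C6. Any closure of ring C from a 2',6'-dihydroxyaryl ketone can use either ortho oxygen, and the wrong one gives the 6-methoxy-8-prenyl isomer, so the synthesis must decide which oxygen becomes O1 and which carbon receives the prenyl group. The two stereocentres are adjacent and trans; C2 is a benzylic ether carbon that is lost whenever the C3/C4 enolate opens ring C, so both centres are best fixed together in an open-chain precursor and transferred by a stereospecific C–O bond formation. The prenyl group, flanked by two phenols, cyclises to chromans in strong acid and is attacked by peracids, dioxiranes, OsO4 and hydrogenation catalysts, while the dihydroflavonol is base-labile (oxidation to the flavonol, ring contraction, epimerisation). The feature the plan exploits lies in ring A: O1 sits on C8a, both carbons ortho to C8a are substituted (C8 by OMe, C4a by the C4 carbonyl), and the prenyl group sits on C6, para to C8a. A prenyl group parked on the phenol oxygen that is to become O1 can therefore reach carbon only at C6, through two consecutive [3,3] shifts that return the linear prenyl isomer, and its departure unmasks exactly the oxygen that has to close ring C. A second relationship helps the run-up: C8 is para to C5, so the OMe oxygen can be introduced para to a free phenol in the phloroacetophenone series, whose two ortho oxygens are equivalent by symmetry.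

## Retrosynthesis

**15 ⇒ 14.** The two O–CH2OMe bonds on O5 and O7 are cut. O5 must stay masked until ring C exists, or it competes for ring closure, and O7 must be masked through the basic steps. MOM ethers survive KOH, hydroperoxide and a mild Lewis acid and fall to dilute acid, which a dihydroflavonol tolerates. Silyl or acyl groups would not survive the aldol step, and benzyl would need hydrogenolysis. The forward step must be acetal cleavage mild enough to spare the prenyl group.

**14 ⇒ 10 (key disconnection).** Two bonds are cut at once, O1–C2 of ring C and C6–CH2 of the prenyl group, and the prenyl group is returned to the oxygen on C2' (the future O1). Cutting only O1–C2 would leave a C-prenylated chalcone epoxide with two competing ortho oxygens and a separate C-prenylation sequence. Cutting only C6–prenyl would leave a late C-alkylation on a sensitive core. The precursor 10 has no ring C, no C–C bond to the prenyl group and a single stereo-element, a trans-epoxide. The forward reaction must deliver a Claisen/Cope sequence to C5' followed by 6-endo opening of the oxirane with inversion.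

**10 ⇒ 9.** Both C–O bonds of the oxirane are cut to give the E-enone 9. Dihydroxylation or electrophilic epoxidation would attack the prenyl ether double bond first. A nucleophilic (hydroperoxide) epoxidation sees only the enone. The forward step must choose the enone face that gives the (2R,3S)-epoxide.

**9 ⇒ 7 + 8.** The Cα=Cβ bond is cut (Claisen–Schmidt condensation), giving the acetophenone 7 and benzaldehyde 8. The fully O-substituted ketone cannot cyclise and needs only aqueous base.

**7 ⇒ 6 ⇒ 4 (via 5).** First the MOM group on the chelated oxygen is removed (6), then the C3'–OMe bond is cut. In 4 the only free phenol is para to C3', so an oxidative methoxylation through the quinone monoketal 5 must place the OMe between the O-prenyl and O-MOM carbons. The alternative, starting from 2-methoxyphloroglucinol, would carry the OMe from the outset but would leave two ortho OH groups that differ only in their neighbours and would have to be told apart by selective protection. Here the position is enforced by a para relationship.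

**4 ⇒ 2 + 3 ⇒ 1.** The O–prenyl and O–MOM bonds are cut. Phloroacetophenone 1 is symmetric: its two ortho OH groups are equivalent, so whichever receives the prenyl group gives the same compound. The 4-OH is set apart because it is the only one not hydrogen-bonded to the ketone. Three commercial materials (1, 3, 8) remain.

## Roads not taken

**Alternative 1:** the obvious route. Cut only O1–C2: build a chalcone epoxide with the prenyl group already on carbon and every phenol protected, the tris-MOM epoxy ketone A1, then remove the MOM groups with acid so that a 2'-OH opens the epoxide. The acid frees both ortho oxygens of A1 together. They differ only in having OMe or prenyl as neighbour, and closure through the second gives the 6-methoxy-8-prenyl isomer A2. A1 also needs a separate C-prenylation sequence at the acetophenone stage. The chosen plan unmasks a single, predetermined oxygen and obtains the C-prenyl group from the protecting group.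

**Alternative 2:** cut C2–Ph and C3–OH. Asymmetric conjugate addition of phenylboronic acid (Pd(II)/pyridine-oxazoline or Rh/diene) to the chromone A3 would give the (2S)-flavanone A4, followed by α-hydroxylation at C3 by enolisation and electrophilic oxidation (Rubottom or Davis type). The stereocentres are set in two separate operations. Enolisation of A4 opens ring C by β-elimination of the phenoxide and endangers C2, and dioxirane or peracid oxidants also epoxidise the prenyl group. A3 still contains the whole ring-A problem (which oxygen is O1, where the prenyl group goes) and costs as many steps as 10.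

**Alternative 3:** cut C6–prenyl last. The prenyl-free core A5 has C6 as its only aromatic C–H. O-alkylation at O7 with a 1,1-dimethylpropargyl electrophile and semihydrogenation would give the 7-O-(1,1-dimethylallyl) ether A6, and an ortho-Claisen rearrangement (C8 blocked) would deliver the prenyl group to C6. This adds three steps on a base- and heat-sensitive dihydroflavonol, needs O7 to be told apart from O3 and O5, and A5 itself still needs the O1/O5 decision. In the chosen plan the same sigmatropic logic is moved to the oxygen that becomes O1, where it also triggers ring closure.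

Key step: step 7

## Route

Step 1
Reactants: 1 1-(2,4,6-trihydroxyphenyl)ethan-1-one (phloroacetophenone)
Product: 2 1-[2,6-dihydroxy-4-(methoxymethoxy)phenyl]ethan-1-one
Conditions: MOMCl (1.05 equiv), K2CO3, acetone, 0 °C to rt
Reagents that add atoms: chloromethyl methyl ether (MOMCl), COCCl
Why: Williamson-type O-alkylation; the 4-OH is the only phenol not hydrogen-bonded to the acetyl group and the most acidic, so one equivalent of MOMCl should react there first, and the symmetry of the ring is kept.

Step 2
Reactants: 2 1-[2,6-dihydroxy-4-(methoxymethoxy)phenyl]ethan-1-one; 3 1-bromo-3-methylbut-2-ene (prenyl bromide)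
Product: 4 1-{2-hydroxy-4-(methoxymethoxy)-6-[(3-methylbut-2-en-1-yl)oxy]phenyl}ethan-1-one
Conditions: K2CO3, acetone, reflux
Reagents that add atoms: none
Why: Williamson ether synthesis; the two chelated OH groups of 2 are equivalent, and after the first O-alkylation the remaining OH is more strongly chelated and less acidic, so mono-etherification should dominate, and weak base in acetone favours O- over C-alkylation.

Step 3
Reactants: 4 1-{2-hydroxy-4-(methoxymethoxy)-6-[(3-methylbut-2-en-1-yl)oxy]phenyl}ethan-1-one
Product: 6 1-{6-hydroxy-3-methoxy-4-(methoxymethoxy)-2-[(3-methylbut-2-en-1-yl)oxy]phenyl}ethan-1-one, via quinone monoketal 5 (not isolated)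
Conditions: PhI(OAc)2 (2.2 equiv), MeOH, 0 °C; then Zn, AcOH, rt
Reagents that add atoms: methanol, CO
Why: Hypervalent-iodine phenol oxidation to a p-quinone monoketal followed by reductive rearomatisation; the only free phenol directs methanol to its para carbon, which lies between the O-prenyl and O-MOM carbons, and Zn/AcOH then expels one methanol from 5 to leave the p-methoxyphenol.

Step 4
Reactants: 6 1-{6-hydroxy-3-methoxy-4-(methoxymethoxy)-2-[(3-methylbut-2-en-1-yl)oxy]phenyl}ethan-1-one
Product: 7 1-{3-methoxy-4,6-bis(methoxymethoxy)-2-[(3-methylbut-2-en-1-yl)oxy]phenyl}ethan-1-one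
Conditions: NaH, MOMCl, DMF, 0 °C
Reagents that add atoms: chloromethyl methyl ether (MOMCl), COCCl
Why: O-alkylation of the sodium phenoxide (NaH breaks the hydrogen bond to the ketone); masking this oxygen ensures that only the prenyl-bearing oxygen can later become O1.

Step 5
Reactants: 7 1-{3-methoxy-4,6-bis(methoxymethoxy)-2-[(3-methylbut-2-en-1-yl)oxy]phenyl}ethan-1-one; 8 benzaldehyde
Product: 9 (E)-1-{3-methoxy-4,6-bis(methoxymethoxy)-2-[(3-methylbut-2-en-1-yl)oxy]phenyl}-3-phenylprop-2-en-1-one
Conditions: KOH, EtOH–H2O, rt
Reagents that add atoms: none
Why: Claisen–Schmidt condensation; the fully O-substituted acetophenone cannot cyclise, E1cB dehydration gives the E-enone, and MOM and prenyl ethers are stable to base.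

Step 6
Reactants: 9 (E)-1-{3-methoxy-4,6-bis(methoxymethoxy)-2-[(3-methylbut-2-en-1-yl)oxy]phenyl}-3-phenylprop-2-en-1-one
Product: 10 {3-methoxy-4,6-bis(methoxymethoxy)-2-[(3-methylbut-2-en-1-yl)oxy]phenyl}[(2R,3S)-3-phenyloxiran-2-yl]methanone
Conditions: poly-L-leucine, urea–H2O2, DBU, THF, rt
Reagents that add atoms: hydrogen peroxide (used as its urea adduct), OO
Why: Juliá–Colonna epoxidation (Weitz–Scheffer type conjugate addition of hydroperoxide and ring closure inside the helical polypeptide); the nucleophilic oxidant attacks only the enone and leaves the prenyl double bond alone, and the L-polypeptide is the one that gives the (αR,βS)-epoxide in the chalcone series, which fixes both stereocentres of the target.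

Step 7
Reactants: 10 {3-methoxy-4,6-bis(methoxymethoxy)-2-[(3-methylbut-2-en-1-yl)oxy]phenyl}[(2R,3S)-3-phenyloxiran-2-yl]methanone
Product: 14 (2R,3R)-3-hydroxy-8-methoxy-5,7-bis(methoxymethoxy)-6-(3-methylbut-2-en-1-yl)-2-phenyl-2,3-dihydro-4H-chromen-4-one, via ortho-dienone 11 (not isolated), via para-dienone 12 (not isolated), via phenol epoxide 13 (not isolated)
Conditions: Eu(fod)3 (10 mol %), PhCl, 100 °C, sealed tube
Reagents that add atoms: none
Why: Proposed new method: Eu(III) chelation between the ketone and the ether oxygen on C2' should trigger a [3,3] shift of the prenyl group onto the OMe-bearing ortho carbon C3' (dienone 11), a Cope [3,3] shift should then carry it to C5', the only ring carbon with hydrogen and para to the ether oxygen, as a linear prenyl group (12), and tautomerisation should give phenol 13. The closest known reaction types are the Eu(fod)3-catalysed Claisen–Cope rearrangement of 5-O-prenylflavanones, the thermal para-Claisen rearrangement of 2'-prenyloxyacetophenones and of allyl 2-acyl-6-methoxyphenyl ethers, and the cyclisation of 2'-hydroxychalcone epoxides, whereas their union in one operation on an epoxy ketone is new. Phenol 13, held beside the oxirane by its hydrogen bond to the ketone, should open the Lewis-acid-activated epoxide at the benzylic carbon in a 6-endo-tet closure that forms the pyranone ring C (O1–C2). C2 is set by inversion at the benzylic carbon (S in 10, R in 14) and C3 is the untouched α-carbon whose C–O bond is retained, so the trans-(2R,3R) pair follows from the (2R,3S)-epoxide. Regioselectivity at carbon is secured by the substrate, since both ortho positions of the migrating oxygen are blocked (OMe and acyl) and the two allyl inversions return the linear isomer, so a concerted and an ion-pair pathway end at the same carbon. Regioselectivity at oxygen is secured because only the oxygen that carried the prenyl group is unmasked while the other ortho oxygen remains a MOM ether, which excludes the 6-methoxy-8-prenyl isomer. 6-endo attack should beat 5-exo attack because the distal carbon is benzylic and the proximal one is deactivated by the adjacent carbonyl.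

Step 8
Reactants: 14 (2R,3R)-3-hydroxy-8-methoxy-5,7-bis(methoxymethoxy)-6-(3-methylbut-2-en-1-yl)-2-phenyl-2,3-dihydro-4H-chromen-4-one
Product: 15 (2R,3R)-3,5,7-trihydroxy-8-methoxy-6-(3-methylbut-2-en-1-yl)-2-phenyl-2,3-dihydro-4H-chromen-4-one
Conditions: HCl (1 M) in MeOH, 40 °C
Reagents that add atoms: none
Why: Acid-catalysed acetal methanolysis; the dihydroflavonol is stable to dilute acid and trans is its thermodynamic form, so neither stereocentre should move, and low acid strength and temperature are chosen so that the prenyl group between the freed 5-OH and 7-OH is not cyclised to a chroman.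

## Compound list

1 | 1-(2,4,6-trihydroxyphenyl)ethan-1-one | CC(=O)c1c(O)cc(O)cc1O | starting material
2 | 1-[2,6-dihydroxy-4-(methoxymethoxy)phenyl]ethan-1-one | CC(=O)c1c(O)cc(OCOC)cc1O | intermediate
3 | 1-bromo-3-methylbut-2-ene | CC(C)=CCBr | starting material
4 | 1-{2-hydroxy-4-(methoxymethoxy)-6-[(3-methylbut-2-en-1-yl)oxy]phenyl}ethan-1-one | CC(=O)c1c(O)cc(OCOC)cc1OCC=C(C)C | intermediate
5 | 2-acetyl-4,4-dimethoxy-5-(methoxymethoxy)-3-[(3-methylbut-2-en-1-yl)oxy]cyclohexa-2,5-dien-1-one | CC(=O)C1=C(OCC=C(C)C)C(OC)(OC)C(OCOC)=CC1=O | intermediate (not isolated)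
6 | 1-{6-hydroxy-3-methoxy-4-(methoxymethoxy)-2-[(3-methylbut-2-en-1-yl)oxy]phenyl}ethan-1-one | CC(=O)c1c(O)cc(OCOC)c(OC)c1OCC=C(C)C | intermediate
7 | 1-{3-methoxy-4,6-bis(methoxymethoxy)-2-[(3-methylbut-2-en-1-yl)oxy]phenyl}ethan-1-one | CC(=O)c1c(OCOC)cc(OCOC)c(OC)c1OCC=C(C)C | intermediate
8 | benzaldehyde | O=Cc1ccccc1 | starting material
9 | (E)-1-{3-methoxy-4,6-bis(methoxymethoxy)-2-[(3-methylbut-2-en-1-yl)oxy]phenyl}-3-phenylprop-2-en-1-one | O=C(/C=C/c1ccccc1)c1c(OCOC)cc(OCOC)c(OC)c1OCC=C(C)C | intermediate
10 | {3-methoxy-4,6-bis(methoxymethoxy)-2-[(3-methylbut-2-en-1-yl)oxy]phenyl}[(2R,3S)-3-phenyloxiran-2-yl]methanone | O=C([C@@H]1O[C@H]1c1ccccc1)c1c(OCOC)cc(OCOC)c(OC)c1OCC=C(C)C | intermediate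
11 | 6-methoxy-3,5-bis(methoxymethoxy)-6-(2-methylbut-3-en-2-yl)-2-{[(2R,3S)-3-phenyloxiran-2-yl]carbonyl}cyclohexa-2,4-dien-1-one (both epimers at the sp3 ring carbon) | O=C([C@@H]1O[C@H]1c1ccccc1)C1=C(OCOC)C=C(OCOC)C(OC)(C(C)(C)C=C)C1=O | intermediate (not isolated)
12 | 2-methoxy-3,5-bis(methoxymethoxy)-4-(3-methylbut-2-en-1-yl)-6-{[(2R,3S)-3-phenyloxiran-2-yl]carbonyl}cyclohexa-2,5-dien-1-one (both epimers at the sp3 ring carbon) | O=C([C@@H]1O[C@H]1c1ccccc1)C1=C(OCOC)C(CC=C(C)C)C(OCOC)=C(OC)C1=O | intermediate (not isolated)
13 | [2-hydroxy-3-methoxy-4,6-bis(methoxymethoxy)-5-(3-methylbut-2-en-1-yl)phenyl][(2R,3S)-3-phenyloxiran-2-yl]methanone | O=C([C@@H]1O[C@H]1c1ccccc1)c1c(OCOC)c(CC=C(C)C)c(OCOC)c(OC)c1O | intermediate (not isolated)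
14 | (2R,3R)-3-hydroxy-8-methoxy-5,7-bis(methoxymethoxy)-6-(3-methylbut-2-en-1-yl)-2-phenyl-2,3-dihydro-4H-chromen-4-one | COc1c(OCOC)c(CC=C(C)C)c(OCOC)c2c1O[C@H](c1ccccc1)[C@@H](O)C2=O | intermediate
15 | (2R,3R)-3,5,7-trihydroxy-8-methoxy-6-(3-methylbut-2-en-1-yl)-2-phenyl-2,3-dihydro-4H-chromen-4-one | COc1c(O)c(CC=C(C)C)c(O)c2c1O[C@H](c1ccccc1)[C@@H](O)C2=O | target

## Step count and least certain steps

Total step count: 8. Longest linear sequence: 8 steps (1 to 15).

**Step 7 (key step, proposed new method).** Three processes may interfere. The oxirane may not survive the temperature and Lewis acid needed for two [3,3] shifts through a fully substituted ortho carbon (acyl-shift rearrangement of the epoxy ketone, or opening before the phenol is free). Heterolysis of the prenyl ether (loss of the C5 unit) may outrun rearrangement and lead to ring closure without C-prenylation. Partial ionisation at the benzylic carbon would lower the trans selectivity; this would give the separable 2,3-cis diastereomer, not the enantiomer. Fallback with known chemistry, separating rearrangement from ring closure: the route sets out from 7. Thermal para-Claisen–Cope rearrangement in N,N-diethylaniline at about 190 °C, the protocol known for 2'-prenyloxyacetophenones, should give the C-prenylated phenol F1. O-Allylation (allyl bromide, K2CO3) should give its allyl ether F2, which is thermally inert because both ortho positions and the para position are now substituted. Claisen–Schmidt condensation with 8 should give the chalcone F3, and Juliá–Colonna epoxidation the (2R,3S)-epoxide F4. Pd(PPh3)4/morpholine removes the allyl group under neutral conditions and releases 13, which closes to 14 (with catalytic PPTS if needed). The fallback comes back to the route at 14.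

**Step 3.** The phenoxonium intermediate may be trapped at the ortho carbon and not at the para carbon, which is flanked by two alkoxy groups. It may also be captured by the double bond of the neighbouring prenyl ether, or the second oxidation may stall. Fallback: a radical para-oxidation in place of cation trapping. From 4, Fremy's salt (buffered aqueous acetone) should give the p-quinone F5, the only quinone possible while the para position is free. Sodium dithionite should reduce it to the hydroquinone F6. One equivalent of MeI with K2CO3 should then methylate the non-chelated hydroxyl and leave the ketone-bonded one. The fallback returns at 6.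

**Step 6.** Conversion or facial selectivity may be poor, because the 2',6'-disubstituted aryl ketone is twisted out of conjugation and bulkier than the chalcones on which the polypeptide works best. Fallback: reagent-controlled epoxidation at the alcohol oxidation level. From 9, Luche reduction (NaBH4, CeCl3) should give the racemic allylic alcohol F7. Sharpless kinetic-resolution epoxidation (Ti(OiPr)4, L-(+)-diisopropyl tartrate, 0.6 equiv TBHP, −20 °C) uses the tartrate that converts (E)-cinnamyl alcohol into its (2S,3S)-epoxide. It should convert the fast-reacting enantiomer into the erythro epoxy alcohol F8 and leave the prenyl ether, which is not an allylic alcohol, untouched. Dess–Martin oxidation of F8 returns to the route at 10. The price is that at most half of the material is used.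

**Step 8.** The prenyl group may cyclise onto the freed 5-OH or 7-OH, or add HCl or methanol across its double bond, under protic acid. Fallback: aprotic transfer of the MOM carbon to sulfur (ZnBr2, n-PrSH, CH2Cl2, 0 °C), a Lewis-acid/soft-nucleophile cleavage in which no protic acid builds up beside the alkene. It sets out from 14, arrives at 15 and makes no new compound.

**Step 2.** The ambident phloroglucinol phenoxide may be alkylated at carbon, or both hydroxyls may be etherified. Fallback: Mitsunobu etherification of the neutral phenol with 3-methylbut-2-en-1-ol (PPh3, DIAD, THF), which can only alkylate oxygen. It sets out from 2, returns at 4 and makes no new compound.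

## Further compounds

F1 | step 7 | 1-[2-hydroxy-3-methoxy-4,6-bis(methoxymethoxy)-5-(3-methylbut-2-en-1-yl)phenyl]ethan-1-one | CC(=O)c1c(OCOC)c(CC=C(C)C)c(OCOC)c(OC)c1O
F2 | step 7 | 1-[3-methoxy-4,6-bis(methoxymethoxy)-5-(3-methylbut-2-en-1-yl)-2-(prop-2-en-1-yloxy)phenyl]ethan-1-one | CC(=O)c1c(OCOC)c(CC=C(C)C)c(OCOC)c(OC)c1OCC=C
F3 | step 7 | (E)-1-[3-methoxy-4,6-bis(methoxymethoxy)-5-(3-methylbut-2-en-1-yl)-2-(prop-2-en-1-yloxy)phenyl]-3-phenylprop-2-en-1-one | O=C(/C=C/c1ccccc1)c1c(OCOC)c(CC=C(C)C)c(OCOC)c(OC)c1OCC=C
F4 | step 7 | [3-methoxy-4,6-bis(methoxymethoxy)-5-(3-methylbut-2-en-1-yl)-2-(prop-2-en-1-yloxy)phenyl][(2R,3S)-3-phenyloxiran-2-yl]methanone | O=C([C@@H]1O[C@H]1c1ccccc1)c1c(OCOC)c(CC=C(C)C)c(OCOC)c(OC)c1OCC=C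
F5 | step 3 | 2-acetyl-5-(methoxymethoxy)-3-[(3-methylbut-2-en-1-yl)oxy]cyclohexa-2,5-diene-1,4-dione | CC(=O)C1=C(OCC=C(C)C)C(=O)C(OCOC)=CC1=O
F6 | step 3 | 1-{3,6-dihydroxy-4-(methoxymethoxy)-2-[(3-methylbut-2-en-1-yl)oxy]phenyl}ethan-1-one | CC(=O)c1c(O)cc(OCOC)c(O)c1OCC=C(C)C
F7 | step 6 | (±)-(E)-1-{3-methoxy-4,6-bis(methoxymethoxy)-2-[(3-methylbut-2-en-1-yl)oxy]phenyl}-3-phenylprop-2-en-1-ol | OC(/C=C/c1ccccc1)c1c(OCOC)cc(OCOC)c(OC)c1OCC=C(C)C
F8 | step 6 | (S)-{3-methoxy-4,6-bis(methoxymethoxy)-2-[(3-methylbut-2-en-1-yl)oxy]phenyl}[(2S,3S)-3-phenyloxiran-2-yl]methanol | O[C@@H](c1c(OCOC)cc(OCOC)c(OC)c1OCC=C(C)C)[C@@H]1O[C@H]1c1ccccc1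
F0 | step 8 | none | none
F0 | step 2 | none | none
A1 | alternative 1 | [3-methoxy-2,4,6-tris(methoxymethoxy)-5-(3-methylbut-2-en-1-yl)phenyl][(2R,3S)-3-phenyloxiran-2-yl]methanone | O=C([C@@H]1O[C@H]1c1ccccc1)c1c(OCOC)c(CC=C(C)C)c(OCOC)c(OC)c1OCOC
A2 | alternative 1 | (2R,3R)-3,5,7-trihydroxy-6-methoxy-8-(3-methylbut-2-en-1-yl)-2-phenyl-2,3-dihydro-4H-chromen-4-one | COc1c(O)c(CC=C(C)C)c2O[C@H](c3ccccc3)[C@@H](O)C(=O)c2c1O
A3 | alternative 2 | 8-methoxy-5,7-bis(methoxymethoxy)-6-(3-methylbut-2-en-1-yl)-4H-chromen-4-one | O=c1ccoc2c(OC)c(OCOC)c(CC=C(C)C)c(OCOC)c12
A4 | alternative 2 | (2S)-8-methoxy-5,7-bis(methoxymethoxy)-6-(3-methylbut-2-en-1-yl)-2-phenyl-2,3-dihydro-4H-chromen-4-one | COc1c(OCOC)c(CC=C(C)C)c(OCOC)c2c1O[C@H](c1ccccc1)CC2=O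
A5 | alternative 3 | (2R,3R)-3,5,7-trihydroxy-8-methoxy-2-phenyl-2,3-dihydro-4H-chromen-4-one | COc1c(O)cc(O)c2c1O[C@H](c1ccccc1)[C@@H](O)C2=O
A6 | alternative 3 | (2R,3R)-3,5-dihydroxy-8-methoxy-7-[(2-methylbut-3-en-2-yl)oxy]-2-phenyl-2,3-dihydro-4H-chromen-4-one | COc1c(OC(C)(C)C=C)cc(O)c2c1O[C@H](c1ccccc1)[C@@H](O)C2=O
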